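**Retrosynthetic overview**
- The strategy rests on the trans-fused α-methylene-γ-lactone (ring O–C6–C7–C11–C12). C13=C11–C7 is read as the transposed allyl unit of a 3-(bromomethyl)butenolide, and C7 is bonded to the carbinol carbon C8, so the C7–C8 bond is cut. This opens the ten-membered carbocycle to the bromo aldehyde 26.
- Ring order: the butenolide first (C6–OH esterified with 2-(bromomethyl)acrylic acid, then ring-closing metathesis), the ten-membered ring last (CrCl2).
- Chain: C8–C10 from (S)-glyceraldehyde acetonide; the Z C1=C10 iodide by anti-carbomagnesiation; C2 by catalytic asymmetric propargylation of the Z enal; the E C4=C5 iodide by carboalumination; C6 by catalytic asymmetric alkenylzinc addition to acrolein.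
- After ring closure: angelate at C8, triethylsilyl-to-acetate exchange at C9, desilylation at C2.

Key step: step 15

Remark: germacranolide numbering (C1–C15) is used for all intermediates. The facial sense of the two catalyst-controlled additions (steps 7 and 10) is assigned from the accepted models of these catalysts; the antipodal catalyst would be used if the sense were reversed.

**Step 1**
Reactants: 1 (S)-2,2-dimethyl-1,3-dioxolane-4-carbaldehyde
Product: 2 (R)-4-ethynyl-2,2-dimethyl-1,3-dioxolane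
Conditions: dimethyl (1-diazo-2-oxopropyl)phosphonate, K2CO3, MeOH, 0 °C to rt
Reagents that add atoms: dimethyl (1-diazo-2-oxopropyl)phosphonate, COP(=O)(OC)C(=[N+]=[N-])C(C)=O
Why: Seyferth–Gilbert homologation in the Ohira–Bestmann form turns the aldehyde into the terminal alkyne (C10≡C1) under mild carbonate conditions that should leave the α-oxygenated centre C9 intact; no stereocentre is formed.

**Step 2**
Reactants: 2 (R)-4-ethynyl-2,2-dimethyl-1,3-dioxolane
Product: 3 (R)-but-3-yne-1,2-diol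
Conditions: Dowex 50W (H+ form), MeOH–H2O, rt
Reagents that add atoms: none
Why: Acid-catalysed acetal hydrolysis frees the C8/C9 diol without touching the stereocentre or the alkyne.

**Step 3**
Reactants: 3 (R)-but-3-yne-1,2-diol
Product: 5 (R)-1-[(4-methoxybenzyl)oxy]but-3-yn-2-ol, via stannylene acetal 4 (not isolated)
Conditions: Bu2SnO, toluene, reflux (water removal); then 4-methoxybenzyl chloride, Bu4NI, 90 °C
Reagents that add atoms: 4-methoxybenzyl chloride, COc1ccc(CCl)cc1
Why: Stannylene-acetal-directed O-alkylation of a terminal 1,2-diol takes place at the primary oxygen (C8–O), leaving the propargylic C9 hydroxyl free for the next step.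

**Step 4**
Reactants: 5 (R)-1-[(4-methoxybenzyl)oxy]but-3-yn-2-ol
Product: 7 (2R,3Z)-4-iodo-1-[(4-methoxybenzyl)oxy]-3-methylbut-3-en-2-ol, via oxamagnesacycle 6 (not isolated)
Conditions: MeMgBr (3.5 equiv), CuI (0.2 equiv), THF, −10 °C to rt; then I2, −20 to 0 °C
Reagents that add atoms: methylmagnesium bromide, C[Mg]Br; iodine, II
Why: Copper-catalysed anti-carbomagnesiation of the propargylic magnesium alkoxide puts the methyl group (C14) on the proximal carbon C10 and magnesium on C1 in a five-membered chelate, and iodinolysis with retention should give the Z iodide with iodine cis to C9.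

**Step 5**
Reactants: 7 (2R,3Z)-4-iodo-1-[(4-methoxybenzyl)oxy]-3-methylbut-3-en-2-ol
Product: 8 (2R,3Z)-4-iodo-1-[(4-methoxybenzyl)oxy]-3-methyl-2-[(triethylsilyl)oxy]but-3-ene
Conditions: TESCl, imidazole, DMF, 0 °C
Reagents that add atoms: chlorotriethylsilane, CC[Si](Cl)(CC)CC
Why: Standard silylation of the secondary allylic alcohol installs the C9 protecting group that is later removed selectively in the presence of the C2 silyl ether.

**Step 6**
Reactants: 8 (2R,3Z)-4-iodo-1-[(4-methoxybenzyl)oxy]-3-methyl-2-[(triethylsilyl)oxy]but-3-ene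
Product: 10 (2Z,4R)-5-[(4-methoxybenzyl)oxy]-3-methyl-4-[(triethylsilyl)oxy]pent-2-enal, via Z alkenylmagnesium chloride 9 (not isolated)
Conditions: i-PrMgCl·LiCl, THF, −20 to 0 °C; then DMF, 0 °C; aq. NH4Cl
Reagents that add atoms: N,N-dimethylformamide, CN(C)C=O
Why: Iodine–magnesium exchange with the turbo-Grignard reagent keeps the alkene geometry, the alkenylmagnesium (unlike an alkenyllithium) should not undergo 1,4 O-to-C silyl migration from the cis C9 silyl ether, and Bouveault formylation gives the Z enal (C2).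

**Step 7**
Reactants: 10 (2Z,4R)-5-[(4-methoxybenzyl)oxy]-3-methyl-4-[(triethylsilyl)oxy]pent-2-enal; 11 allenylboronic acid pinacol ester
Product: 13 (4S,5Z,7R)-8-[(4-methoxybenzyl)oxy]-6-methyl-7-[(triethylsilyl)oxy]oct-5-en-1-yn-4-ol, via pinacol borate 12 (not isolated)
Conditions: (S)-TRIP phosphoric acid (10 mol%), 4 Å molecular sieves, toluene, 0 °C; aqueous work-up
Reagents that add atoms: none
Why: Chiral-phosphoric-acid-catalysed propargylation with an allenylboronate runs through a closed six-membered SE2' transition state in which the CH2 terminus bonds to C2, and the catalyst (not the remote C9 centre) should set C2 as S by Si-face attack.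

**Step 8**
Reactants: 13 (4S,5Z,7R)-8-[(4-methoxybenzyl)oxy]-6-methyl-7-[(triethylsilyl)oxy]oct-5-en-1-yn-4-ol
Product: 14 (4S,5Z,7R)-4-[(tert-butyldimethylsilyl)oxy]-8-[(4-methoxybenzyl)oxy]-6-methyl-7-[(triethylsilyl)oxy]oct-5-en-1-yne
Conditions: TBSCl, imidazole, DMF, rt
Reagents that add atoms: tert-butyldimethylsilyl chloride, CC(C)(C)[Si](C)(C)Cl
Why: Standard silylation gives the robust C2 ether that stays in place until the last step.

**Step 9**
Reactants: 14 (4S,5Z,7R)-4-[(tert-butyldimethylsilyl)oxy]-8-[(4-methoxybenzyl)oxy]-6-methyl-7-[(triethylsilyl)oxy]oct-5-en-1-yne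
Product: 16 (1E,4S,5Z,7R)-4-[(tert-butyldimethylsilyl)oxy]-1-iodo-8-[(4-methoxybenzyl)oxy]-2,6-dimethyl-7-[(triethylsilyl)oxy]octa-1,5-diene, via alkenylalane 15 (not isolated)
Conditions: Me3Al (3 equiv), Cp2ZrCl2 (0.5 equiv), CH2Cl2, 0 °C to rt; then I2, THF, −30 °C
Reagents that add atoms: trimethylaluminium, C[Al](C)C; iodine, II
Why: Negishi zirconium-catalysed carboalumination adds methyl (C15) and aluminium syn across the terminal alkyne, methyl to C4 and aluminium to C5, and iodinolysis with retention should give the E iodide.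

**Step 10**
Reactants: 16 (1E,4S,5Z,7R)-4-[(tert-butyldimethylsilyl)oxy]-1-iodo-8-[(4-methoxybenzyl)oxy]-2,6-dimethyl-7-[(triethylsilyl)oxy]octa-1,5-diene; 17 acrolein
Product: 20 (3S,4E,7S,8Z,10R)-7-[(tert-butyldimethylsilyl)oxy]-11-[(4-methoxybenzyl)oxy]-5,9-dimethyl-10-[(triethylsilyl)oxy]undeca-1,4,8-trien-3-ol, via alkenyllithium 18 (not isolated), via alkenyl(ethyl)zinc 19 (not isolated)
Conditions: t-BuLi (2 equiv), Et2O, −78 °C; EtZnCl, −78 to 0 °C; N,N,N',N'-tetraethylethylenediamine; (+)-MIB [3-exo-(morpholino)isoborneol] (10 mol%), acrolein, toluene, −20 °C; aq. NH4Cl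
Reagents that add atoms: none
Why: Iodine–lithium exchange with retention, transmetalation to an alkenyl(ethyl)zinc and amino-alcohol-catalysed enantioselective 1,2-addition (the diamine sequesters the lithium salts that would cause a racemic background) should give the bis-allylic alcohol, with C6 set by the catalyst through Re-face attack on acrolein.

**Step 11**
Reactants: 20 (3S,4E,7S,8Z,10R)-7-[(tert-butyldimethylsilyl)oxy]-11-[(4-methoxybenzyl)oxy]-5,9-dimethyl-10-[(triethylsilyl)oxy]undeca-1,4,8-trien-3-ol; 21 2-(bromomethyl)acrylic acid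
Product: 23 (3S,4E,7S,8Z,10R)-7-[(tert-butyldimethylsilyl)oxy]-11-[(4-methoxybenzyl)oxy]-5,9-dimethyl-10-[(triethylsilyl)oxy]undeca-1,4,8-trien-3-yl 2-(bromomethyl)acrylate, via O-acylisourea 22 (not isolated)
Conditions: DCC, DMAP (5 mol%), CH2Cl2, −20 to 0 °C
Reagents that add atoms: none
Why: Steglich esterification acylates the C6 hydroxyl without breaking the C6–O bond, and the low DMAP loading and low temperature should keep the allylic bromide from being displaced.

**Step 12**
Reactants: 23 (3S,4E,7S,8Z,10R)-7-[(tert-butyldimethylsilyl)oxy]-11-[(4-methoxybenzyl)oxy]-5,9-dimethyl-10-[(triethylsilyl)oxy]undeca-1,4,8-trien-3-yl 2-(bromomethyl)acrylate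
Product: 24 (5R)-3-(bromomethyl)-5-[(1E,4S,5Z,7R)-4-[(tert-butyldimethylsilyl)oxy]-8-[(4-methoxybenzyl)oxy]-2,6-dimethyl-7-[(triethylsilyl)oxy]octa-1,5-dien-1-yl]furan-2(5H)-one
Conditions: second-generation Grubbs catalyst (H2IMes)(PCy3)Cl2Ru=CHPh (10 mol%), CH2Cl2 (0.01 M), reflux
Reagents that add atoms: none
Why: Ring-closing metathesis: the ruthenium carbene loads at the monosubstituted C7 vinyl group and closes onto the 1,1-disubstituted acrylate to give the five-membered butenolide (C7=C11) with loss of ethene; the trisubstituted C4=C5 and C1=C10 alkenes are too hindered to compete and allylic bromides are tolerated.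

**Step 13**
Reactants: 24 (5R)-3-(bromomethyl)-5-[(1E,4S,5Z,7R)-4-[(tert-butyldimethylsilyl)oxy]-8-[(4-methoxybenzyl)oxy]-2,6-dimethyl-7-[(triethylsilyl)oxy]octa-1,5-dien-1-yl]furan-2(5H)-one
Product: 25 (5R)-3-(bromomethyl)-5-[(1E,4S,5Z,7R)-4-[(tert-butyldimethylsilyl)oxy]-8-hydroxy-2,6-dimethyl-7-[(triethylsilyl)oxy]octa-1,5-dien-1-yl]furan-2(5H)-one
Conditions: DDQ, CH2Cl2–pH 7 phosphate buffer (10:1), 0 °C
Reagents that add atoms: none
Why: Oxidative cleavage of the 4-methoxybenzyl ether by DDQ through the benzylic oxocarbenium ion runs under buffered neutral conditions that the silyl ethers, the allylic bromide and the base-sensitive butenolide should survive.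

**Step 14**
Reactants: 25 (5R)-3-(bromomethyl)-5-[(1E,4S,5Z,7R)-4-[(tert-butyldimethylsilyl)oxy]-8-hydroxy-2,6-dimethyl-7-[(triethylsilyl)oxy]octa-1,5-dien-1-yl]furan-2(5H)-one
Product: 26 (2R,3Z,5S,7E)-8-[(2R)-4-(bromomethyl)-5-oxo-2,5-dihydrofuran-2-yl]-5-[(tert-butyldimethylsilyl)oxy]-3,7-dimethyl-2-[(triethylsilyl)oxy]octa-3,7-dienal
Conditions: Dess–Martin periodinane, NaHCO3, CH2Cl2, 0 °C; used at once
Reagents that add atoms: none
Why: Dess–Martin oxidation of the primary alcohol under bicarbonate buffering is mild enough to avoid epimerisation at C9 and conjugation of the β,γ-unsaturated α-silyloxy aldehyde.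

**Step 15**
Reactants: 26 (2R,3Z,5S,7E)-8-[(2R)-4-(bromomethyl)-5-oxo-2,5-dihydrofuran-2-yl]-5-[(tert-butyldimethylsilyl)oxy]-3,7-dimethyl-2-[(triethylsilyl)oxy]octa-3,7-dienal
Product: 28 (2S,6R,7R,8R,9R)-2-[(tert-butyldimethylsilyl)oxy]-8-hydroxy-9-[(triethylsilyl)oxy]germacra-1(10)Z,4E,11(13)-trien-12,6-olide, via allylchromium 27 (not isolated)
Conditions: CrCl2 (10 equiv), THF, rt, slow addition of 26 (final concentration about 2 mM); aqueous work-up
Reagents that add atoms: none
Why: Divalent chromium (two equivalents per bromide) reduces the allylic C13–Br bond to the trivalent allylchromium 27, which adds to the tethered C8 aldehyde through its γ-carbon C7 in a closed six-membered chair transition state, so that C7–C8 forms and the alkene moves to C11=C13; this is the intramolecular Nozaki–Hiyama–Kishi allylation, the way 3-(halomethyl)butenolides are known to add to aldehydes and a known means of closing ten-membered carbocycles. The ten-membered ring closes in the 10-exo-trig mode by allyl transfer, the lactone ring being in place beforehand. C7 is set by C6: bond formation on the butenolide face anti to the C6–C5 bond avoids eclipsing C6–C5 with the new C7–C8 bond on the flat five-membered ring and gives the trans ring fusion. C8 is set relative to C7 by the allyl geometry: the ring holds C6 trans to C13, so with C9 equatorial on the aldehyde the chair gives the C7/C8 anti relationship. The selectivity needed is this chair control over the Felkin–Anh preference of the α-silyloxy aldehyde, which on its own favours the 8,9-anti arrangement and not the 8,9-syn one of the target; the rigid Z C1=C10 alkene and the planar butenolide, which restrict the tether to few reactive conformers and hold C7 near C8, are what the substrate offers to secure it. High dilution suppresses oligomerisation, and the neutral, non-basic medium should leave the enolisable C9 centre and the acidic C6–H untouched.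

**Step 16**
Reactants: 28 (2S,6R,7R,8R,9R)-2-[(tert-butyldimethylsilyl)oxy]-8-hydroxy-9-[(triethylsilyl)oxy]germacra-1(10)Z,4E,11(13)-trien-12,6-olide; 29 angelic acid [(Z)-2-methylbut-2-enoic acid]
Product: 31 (2S,6R,7S,8R,9R)-8-(angeloyloxy)-2-[(tert-butyldimethylsilyl)oxy]-9-[(triethylsilyl)oxy]germacra-1(10)Z,4E,11(13)-trien-12,6-olide, via mixed anhydride 30 (not isolated)
Conditions: 29, 2,4,6-trichlorobenzoyl chloride, Et3N, toluene, rt; then 28, toluene, 80 °C
Reagents that add atoms: none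
Why: Yamaguchi esterification through the preformed mixed anhydride, without a nucleophilic catalyst, should transfer the angeloyl group to the hindered C8 hydroxyl without Z-to-E isomerisation to the tiglate.

**Step 17**
Reactants: 31 (2S,6R,7S,8R,9R)-8-(angeloyloxy)-2-[(tert-butyldimethylsilyl)oxy]-9-[(triethylsilyl)oxy]germacra-1(10)Z,4E,11(13)-trien-12,6-olide
Product: 32 (2S,6R,7S,8R,9R)-8-(angeloyloxy)-2-[(tert-butyldimethylsilyl)oxy]-9-hydroxygermacra-1(10)Z,4E,11(13)-trien-12,6-olide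
Conditions: PPTS (cat.), MeOH–CH2Cl2, 0 °C
Reagents that add atoms: none
Why: Selective desilylation: acid-catalysed methanolysis cleaves the triethylsilyl ether much faster than the bulkier tert-butyldimethylsilyl ether, and the mild acid should not move the angelate.

**Step 18**
Reactants: 32 (2S,6R,7S,8R,9R)-8-(angeloyloxy)-2-[(tert-butyldimethylsilyl)oxy]-9-hydroxygermacra-1(10)Z,4E,11(13)-trien-12,6-olide
Product: 33 (2S,6R,7S,8R,9R)-9-acetoxy-8-(angeloyloxy)-2-[(tert-butyldimethylsilyl)oxy]germacra-1(10)Z,4E,11(13)-trien-12,6-olide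
Conditions: Ac2O, pyridine, DMAP (cat.), CH2Cl2, 0 °C
Reagents that add atoms: acetic anhydride, CC(=O)OC(C)=O
Why: DMAP-catalysed acetylation of the C9 hydroxyl at low temperature should be faster than 1,2-migration of the neighbouring angelate.

**Step 19**
Reactants: 33 (2S,6R,7S,8R,9R)-9-acetoxy-8-(angeloyloxy)-2-[(tert-butyldimethylsilyl)oxy]germacra-1(10)Z,4E,11(13)-trien-12,6-olide
Product: 34 (2S,6R,7S,8R,9R)-9-acetoxy-8-(angeloyloxy)-2-hydroxygermacra-1(10)Z,4E,11(13)-trien-12,6-olide (CNP0316477.1)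
Conditions: HF·pyridine, pyridine, THF, 0 °C to rt
Reagents that add atoms: none
Why: Fluoride-mediated desilylation under buffered, non-basic conditions frees the C2 hydroxyl and should leave both esters and the α-methylene lactone intact.

**Compound list**
1 | (S)-2,2-dimethyl-1,3-dioxolane-4-carbaldehyde | O=C[C@@H]1COC(C)(C)O1 | starting material
2 | (R)-4-ethynyl-2,2-dimethyl-1,3-dioxolane | C#C[C@@H]1COC(C)(C)O1 | intermediate
3 | (R)-but-3-yne-1,2-diol | C#C[C@@H](O)CO | intermediate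
4 | (R)-2,2-dibutyl-4-ethynyl-1,3,2-dioxastannolane (stannylene acetal, not isolated) | C#C[C@@H]1CO[Sn](CCCC)(CCCC)O1 | intermediate
5 | (R)-1-[(4-methoxybenzyl)oxy]but-3-yn-2-ol | C#C[C@@H](O)COCc1ccc(OC)cc1 | intermediate
6 | oxamagnesacycle from anti-carbomagnesiation (Mg on C1 and on O9, not isolated) | CC1=C[Mg]O[C@H]1COCc1ccc(OC)cc1 | intermediate
7 | (2R,3Z)-4-iodo-1-[(4-methoxybenzyl)oxy]-3-methylbut-3-en-2-ol | I/C=C(/C)[C@@H](O)COCc1ccc(OC)cc1 | intermediate
8 | (2R,3Z)-4-iodo-1-[(4-methoxybenzyl)oxy]-3-methyl-2-[(triethylsilyl)oxy]but-3-ene | I/C=C(/C)[C@@H](O[Si](CC)(CC)CC)COCc1ccc(OC)cc1 | intermediate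
9 | Z alkenylmagnesium chloride from 8 (not isolated) | Cl[Mg]/C=C(/C)[C@@H](O[Si](CC)(CC)CC)COCc1ccc(OC)cc1 | intermediate
10 | (2Z,4R)-5-[(4-methoxybenzyl)oxy]-3-methyl-4-[(triethylsilyl)oxy]pent-2-enal | O=C/C=C(/C)[C@@H](O[Si](CC)(CC)CC)COCc1ccc(OC)cc1 | intermediate
11 | allenylboronic acid pinacol ester | C=C=CB1OC(C)(C)C(C)(C)O1 | starting material
12 | pinacol borate of 13 (not isolated) | C#CC[C@H](OB1OC(C)(C)C(C)(C)O1)/C=C(/C)[C@@H](O[Si](CC)(CC)CC)COCc1ccc(OC)cc1 | intermediate
13 | (4S,5Z,7R)-8-[(4-methoxybenzyl)oxy]-6-methyl-7-[(triethylsilyl)oxy]oct-5-en-1-yn-4-ol | C#CC[C@H](O)/C=C(/C)[C@@H](O[Si](CC)(CC)CC)COCc1ccc(OC)cc1 | intermediate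
14 | (4S,5Z,7R)-4-[(tert-butyldimethylsilyl)oxy]-8-[(4-methoxybenzyl)oxy]-6-methyl-7-[(triethylsilyl)oxy]oct-5-en-1-yne | C#CC[C@H](O[Si](C)(C)C(C)(C)C)/C=C(/C)[C@@H](O[Si](CC)(CC)CC)COCc1ccc(OC)cc1 | intermediate
15 | E alkenyl(dimethyl)alane from 14 (not isolated) | C[Al](C)/C=C(\C)C[C@H](O[Si](C)(C)C(C)(C)C)/C=C(/C)[C@@H](O[Si](CC)(CC)CC)COCc1ccc(OC)cc1 | intermediate
16 | (1E,4S,5Z,7R)-4-[(tert-butyldimethylsilyl)oxy]-1-iodo-8-[(4-methoxybenzyl)oxy]-2,6-dimethyl-7-[(triethylsilyl)oxy]octa-1,5-diene | I/C=C(\C)C[C@H](O[Si](C)(C)C(C)(C)C)/C=C(/C)[C@@H](O[Si](CC)(CC)CC)COCc1ccc(OC)cc1 | intermediate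
17 | acrolein | C=CC=O | starting material
18 | E alkenyllithium from 16 (not isolated) | [Li]/C=C(\C)C[C@H](O[Si](C)(C)C(C)(C)C)/C=C(/C)[C@@H](O[Si](CC)(CC)CC)COCc1ccc(OC)cc1 | intermediate
19 | E alkenyl(ethyl)zinc from 18 (not isolated) | CC[Zn]/C=C(\C)C[C@H](O[Si](C)(C)C(C)(C)C)/C=C(/C)[C@@H](O[Si](CC)(CC)CC)COCc1ccc(OC)cc1 | intermediate
20 | (3S,4E,7S,8Z,10R)-7-[(tert-butyldimethylsilyl)oxy]-11-[(4-methoxybenzyl)oxy]-5,9-dimethyl-10-[(triethylsilyl)oxy]undeca-1,4,8-trien-3-ol | C=C[C@H](O)/C=C(\C)C[C@H](O[Si](C)(C)C(C)(C)C)/C=C(/C)[C@@H](O[Si](CC)(CC)CC)COCc1ccc(OC)cc1 | intermediate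
21 | 2-(bromomethyl)acrylic acid | C=C(CBr)C(=O)O | starting material
22 | O-acylisourea of 21 with DCC (not isolated) | C=C(CBr)C(=O)OC(=NC1CCCCC1)NC1CCCCC1 | intermediate
23 | (3S,4E,7S,8Z,10R)-7-[(tert-butyldimethylsilyl)oxy]-11-[(4-methoxybenzyl)oxy]-5,9-dimethyl-10-[(triethylsilyl)oxy]undeca-1,4,8-trien-3-yl 2-(bromomethyl)acrylate | C=C[C@H](OC(=O)C(=C)CBr)/C=C(\C)C[C@H](O[Si](C)(C)C(C)(C)C)/C=C(/C)[C@@H](O[Si](CC)(CC)CC)COCc1ccc(OC)cc1 | intermediate
24 | (5R)-3-(bromomethyl)-5-[(1E,4S,5Z,7R)-4-[(tert-butyldimethylsilyl)oxy]-8-[(4-methoxybenzyl)oxy]-2,6-dimethyl-7-[(triethylsilyl)oxy]octa-1,5-dien-1-yl]furan-2(5H)-one | BrCC1=C[C@@H](/C=C(\C)C[C@H](O[Si](C)(C)C(C)(C)C)/C=C(/C)[C@@H](O[Si](CC)(CC)CC)COCc2ccc(OC)cc2)OC1=O | intermediate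
25 | (5R)-3-(bromomethyl)-5-[(1E,4S,5Z,7R)-4-[(tert-butyldimethylsilyl)oxy]-8-hydroxy-2,6-dimethyl-7-[(triethylsilyl)oxy]octa-1,5-dien-1-yl]furan-2(5H)-one | BrCC1=C[C@@H](/C=C(\C)C[C@H](O[Si](C)(C)C(C)(C)C)/C=C(/C)[C@@H](O[Si](CC)(CC)CC)CO)OC1=O | intermediate
26 | (2R,3Z,5S,7E)-8-[(2R)-4-(bromomethyl)-5-oxo-2,5-dihydrofuran-2-yl]-5-[(tert-butyldimethylsilyl)oxy]-3,7-dimethyl-2-[(triethylsilyl)oxy]octa-3,7-dienal (key-step precursor) | BrCC1=C[C@@H](/C=C(\C)C[C@H](O[Si](C)(C)C(C)(C)C)/C=C(/C)[C@@H](O[Si](CC)(CC)CC)C=O)OC1=O | intermediate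
27 | allyl(dichloro)chromium from 26, trivalent chromium on C13 (not isolated) | Cl[Cr](Cl)CC1=C[C@@H](/C=C(\C)C[C@H](O[Si](C)(C)C(C)(C)C)/C=C(/C)[C@@H](O[Si](CC)(CC)CC)C=O)OC1=O | intermediate
28 | (2S,6R,7R,8R,9R)-2-[(tert-butyldimethylsilyl)oxy]-8-hydroxy-9-[(triethylsilyl)oxy]germacra-1(10)Z,4E,11(13)-trien-12,6-olide (key-step product) | C=C1C(=O)O[C@@H]2/C=C(\C)C[C@H](O[Si](C)(C)C(C)(C)C)/C=C(/C)[C@@H](O[Si](CC)(CC)CC)[C@H](O)[C@@H]12 | intermediate
29 | angelic acid, (Z)-2-methylbut-2-enoic acid | C/C=C(/C)C(=O)O | starting material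
30 | angelic 2,4,6-trichlorobenzoic anhydride (not isolated) | C/C=C(/C)C(=O)OC(=O)c1c(Cl)cc(Cl)cc1Cl | intermediate
31 | (2S,6R,7S,8R,9R)-8-(angeloyloxy)-2-[(tert-butyldimethylsilyl)oxy]-9-[(triethylsilyl)oxy]germacra-1(10)Z,4E,11(13)-trien-12,6-olide | C=C1C(=O)O[C@@H]2/C=C(\C)C[C@H](O[Si](C)(C)C(C)(C)C)/C=C(/C)[C@@H](O[Si](CC)(CC)CC)[C@H](OC(=O)/C(C)=C\C)[C@@H]12 | intermediate
32 | (2S,6R,7S,8R,9R)-8-(angeloyloxy)-2-[(tert-butyldimethylsilyl)oxy]-9-hydroxygermacra-1(10)Z,4E,11(13)-trien-12,6-olide | C=C1C(=O)O[C@@H]2/C=C(\C)C[C@H](O[Si](C)(C)C(C)(C)C)/C=C(/C)[C@@H](O)[C@H](OC(=O)/C(C)=C\C)[C@@H]12 | intermediate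
33 | (2S,6R,7S,8R,9R)-9-acetoxy-8-(angeloyloxy)-2-[(tert-butyldimethylsilyl)oxy]germacra-1(10)Z,4E,11(13)-trien-12,6-olide | C=C1C(=O)O[C@@H]2/C=C(\C)C[C@H](O[Si](C)(C)C(C)(C)C)/C=C(/C)[C@@H](OC(C)=O)[C@H](OC(=O)/C(C)=C\C)[C@@H]12 | intermediate
34 | (2S,6R,7S,8R,9R)-9-acetoxy-8-(angeloyloxy)-2-hydroxygermacra-1(10)Z,4E,11(13)-trien-12,6-olide, CNP0316477.1 | C=C1C(=O)O[C@@H]2/C=C(\C)C[C@H](O)/C=C(/C)[C@@H](OC(C)=O)[C@H](OC(=O)/C(C)=C\C)[C@@H]12 | target

**Step count**
Total: 19 steps. Longest linear sequence: 19 steps (1 to 34); 14 steps lead to the key-step precursor 26.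

**Steps most likely to fail**

1. Step 15 (ring closure). What may go wrong: facial selectivity at the C8 aldehyde. The Felkin–Anh preference of the α-silyloxy aldehyde, or a boat-like allyl transfer, may win over the chair and give the C8 epimer; oligomerisation may also compete. Fallback: inversion at C8 instead of direct control. Setting out from 26, the same ring closure is run and the C8-epimeric alcohol F1 is carried on. Mitsunobu esterification of it (PPh3, DIAD, angelic acid 29, toluene, 0 °C to rt) displaces the activated C8 oxygen with inversion and installs the angelate in the same operation. The route is rejoined at 31.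

2. Step 10 (C6 carbinol). What may go wrong: poor enantiofacial discrimination with the small aldehyde acrolein, together with its polymerisation under organometallic conditions. Fallback: swap the roles of the partners and bring in C7 as an alkyne. Setting out from 16, iodine–lithium exchange (t-BuLi, Et2O, −78 °C) and formylation with DMF give the E enal F2. Zinc-alkynylide addition of trimethylsilylacetylene under Me2Zn and ProPhenol catalysis (a method established for α,β-unsaturated aldehydes; the ligand antipode that gives the 6R alcohol is taken) gives the silylated propargylic alcohol F3. K2CO3 in MeOH removes the silyl group to give the terminal alkynyl carbinol F4. Red-Al in THF at 0 °C reduces the propargylic alkyne to the vinyl group, and the route is rejoined at 20.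

3. Step 16 (angelate). What may go wrong: Z-to-E isomerisation of the angeloyl unit (tiglate formation) during slow acyl transfer to the hindered C8 hydroxyl, or silyl migration from O9 on heating with amine. Fallback: build the Z enoate on the substrate. Setting out from 28, Steglich esterification with 2-[bis(2,2,2-trifluoroethoxy)phosphoryl]propanoic acid (DCC, DMAP, CH2Cl2, 0 °C) gives the phosphonopropionate ester F5. Still–Gennari olefination (KHMDS, 18-crown-6, THF, −78 °C, then acetaldehyde) forms the Z-2-methylbut-2-enoate, and the route is rejoined at 31.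

**Further compounds**
F1 | step 15 | (2S,6R,7R,8S,9R)-2-[(tert-butyldimethylsilyl)oxy]-8-hydroxy-9-[(triethylsilyl)oxy]germacra-1(10)Z,4E,11(13)-trien-12,6-olide (C8 epimer of 28) | C=C1C(=O)O[C@@H]2/C=C(\C)C[C@H](O[Si](C)(C)C(C)(C)C)/C=C(/C)[C@@H](O[Si](CC)(CC)CC)[C@@H](O)[C@@H]12
F2 | step 10 | (2E,5S,6Z,8R)-5-[(tert-butyldimethylsilyl)oxy]-9-[(4-methoxybenzyl)oxy]-3,7-dimethyl-8-[(triethylsilyl)oxy]nona-2,6-dienal | O=C/C=C(\C)C[C@H](O[Si](C)(C)C(C)(C)C)/C=C(/C)[C@@H](O[Si](CC)(CC)CC)COCc1ccc(OC)cc1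
F3 | step 10 | (3R,4E,7S,8Z,10R)-7-[(tert-butyldimethylsilyl)oxy]-11-[(4-methoxybenzyl)oxy]-5,9-dimethyl-10-[(triethylsilyl)oxy]-1-(trimethylsilyl)undeca-4,8-dien-1-yn-3-ol | C[Si](C)(C)C#C[C@H](O)/C=C(\C)C[C@H](O[Si](C)(C)C(C)(C)C)/C=C(/C)[C@@H](O[Si](CC)(CC)CC)COCc1ccc(OC)cc1
F4 | step 10 | (3R,4E,7S,8Z,10R)-7-[(tert-butyldimethylsilyl)oxy]-11-[(4-methoxybenzyl)oxy]-5,9-dimethyl-10-[(triethylsilyl)oxy]undeca-4,8-dien-1-yn-3-ol | C#C[C@H](O)/C=C(\C)C[C@H](O[Si](C)(C)C(C)(C)C)/C=C(/C)[C@@H](O[Si](CC)(CC)CC)COCc1ccc(OC)cc1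
F5 | step 16 | C8 2-[bis(2,2,2-trifluoroethoxy)phosphoryl]propanoate of 28 (mixture at the phosphonate α-carbon) | C=C1C(=O)O[C@@H]2/C=C(\C)C[C@H](O[Si](C)(C)C(C)(C)C)/C=C(/C)[C@@H](O[Si](CC)(CC)CC)[C@H](OC(=O)C(C)P(=O)(OCC(F)(F)F)OCC(F)(F)F)[C@@H]12
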